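(The numbers belong to no real substance; the result is computed.)

Slowness is what I look for in these flasks: Sub that has slipped over into Int reaches the chains by coming back the way it went.

in all of them: Sub 3.0 M; Tsp 33 mM; time 2.5 min
- birch: Tsp4 6.0 mM
- maple: Tsp4 12 mM
- oak: Tsp4 20 mM

    Tsp → 2 Tsp2 (k1 = 0.00555 s⁻¹)
    Sub + Tsp2 → Tsp3 + Sub2 (k2 = 6.10 × 10⁵ M⁻¹ s⁻¹)
    Sub + Tsp3 → Sub2 + Tsp3, rate k3*[Tsp3]*[Sub] (k3 = 3.60 × 10⁵ M⁻¹ s⁻¹)
    2 Tsp3 → Zed (k4 = 1.0 × 10⁸ M⁻¹ s⁻¹)
    Tsp3 + Tsp4 → Zed2 (k5 = 1.12 × 10⁷ M⁻¹ s⁻¹)
    Sub ⇌ Int (K6 = 0.285, k6 = 0.00183 s⁻¹)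

- a doubled species enters its step squared and goes two at a time
- "hardly changes" means that all values lie within two and a half points (for a concentration: within two and a half percent of the largest)
- run time (birch): 2.5 min

1. amount of Sub2 at the end, in percent of the Sub charged for birch, maple, oak, in this order
2. how that number moves from the first to the last of them (falls, then rises / rises all the way / rises, then falls / hardly changes / falls all the way)

I expect Sub to end up in Sub2, so I ask how much still sits in Int at 2.5 min. Tsp breaks down with rate constant 0.00555 s⁻¹, each Tsp giving two radicals, and its charge can give P = 66.0 mM of them. I take each radical, once it is Tsp3, to be stopped by Tsp4 while Tsp4 lasts; this is the induction period. A Tsp4 charge Q then lasts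

D = ln[P/(P − Q)] / 0.00555 s⁻¹: 17.2 s in birch, 36.2 s in maple, 65.0 s in oak.

At the start of oak, I put Tsp3 near 1.64 × 10⁻⁹ M, so chains take Sub at 5.89 × 10⁻⁴ s⁻¹, slower than the 0.00183 s⁻¹ at which Sub leaks into Int. As a rough step I therefore let Sub do nothing but leak during D. With K = 0.285 and return constant b = 0.00642 s⁻¹, the share of the charge in Int after D is

x = [K/(1 + K)] · (1 − exp[−(0.00183 s⁻¹ + b)D]).

After D, I balance radical birth against Tsp3 meeting Tsp3. That puts Tsp3 near 1.35 × 10⁻⁶ M, and Sub is then taken at 0.487 s⁻¹, far faster than b. In my reckoning free Sub stays low, the return from Int becomes the rate-limiting step, and Int falls by first order with the drain half-life, ln(2)/b = 1.80 min. That is longer than the 1.40 min relaxation half-life of birch, which counts both directions. At time t the share left in Int is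

f = x · exp[−b(t − D)].

Birch: f = 1.25 %, so Sub2 is 98.8 %.

Maple: f = 2.75 %, so Sub2 is 97.2 %.

Oak: f = 5.34 %, so Sub2 is 94.7 %.

The shape of my row from birch to oak is: falls all the way, with oak lower.

The forecast gives 98.6 %, 97.1 % and 94.6 %, falls all the way; my row differs from these by 0.15 percentage points, 0.15 points and 0.061 points. Its ground for the second stage is that “free Sub is consumed within seconds”.

The flask gives 98.6 %, 97.1 % and 94.6 %, falls all the way. In oak at 2.50 min, free Sub stands at 0.091 % of the charge and Int at 5.33 %. The drain half-life 1.80 min, applied to the 8.60 % of Int that oak held at 1.25 min, gives 5.31 % at the end. Applied to the 4.56 % of maple at 1.25 min, it gives 2.82 %, and maple holds 2.82 % of Int at 2.50 min.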